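## The problem

Compound 21 is an isoflavan: ring A is fused to the saturated pyran ring C (O1, C2, C3, C4), C3 carries ring B, and ring B is fused through O2' and C3' to a 2,2-dimethyl-2H-pyran, ring D. C3 is the only stereocentre and must be R. It lies between the methylene groups C2 and C4, so no second stereocentre can direct it, and it has to come from a chiral catalyst or an auxiliary. Ring A is a phloroglucinol and ring B a resorcinol, and their five oxygens end in four different states (methyl ether on O5, free hydroxyl on O7 and O4', ring C ether at O1, ring D ether at O2'), so the protecting groups must tell them apart. The cis-styrene double bond of ring D does not tolerate hydrogenolysis, strong acid or a metal hydride that adds to alkenes, and the electron-rich free phenols oxidise easily; ring D should therefore come late and the last deprotection must be mild and non-reductive. Whenever C2 is at the carbonyl level, H–C3 is flanked by an aryl ester and by ring B and is easily removed, so base must be kept away from such intermediates. The feature that opens the key step is that C2 is a single carbon between C3 and O1: removed as carbon monoxide, it leaves a stilbene whose C3=C4 alkene joins ring B to ring A and whose phenol oxygen on C8a sits where it can trap an acyl group on C3.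

## Retrosynthesis

**21 from 20.** The two O–Si bonds on O7 and O4' are cut last. Silyl ethers are preferred to benzyl ethers here because the ring D alkene rules out a final hydrogenolysis. The precursor 20 differs from the target only by two robust protecting groups, and the forward step need only be non-acidic and non-reductive.

**20 from 15 and 16.** Ring D is opened at the bond from C3' to its vinyl carbon and at the bond from O2' to the quaternary carbon. This leads through the aryl propargyl ether 17 to phenol 15 and 3-chloro-3-methylbut-1-yne 16. Carrying ring D from the start would expose its alkene to the palladium hydride of the key step and would forbid a benzyl group on O2'. In 15 only C3' is free next to the 2'-hydroxyl, so the forward Claisen rearrangement has one place to go.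

**15 from 14.** The O–benzyl bond on O2' is cut. Benzyl on O2' against silyl on O7 and O4' is what lets one phenol be freed alone. The forward hydrogenolysis meets no alkene at this stage.

**14 from 12 through 13.** The O1–C2 bond is cut and C2 is returned to the carbonyl level, giving lactone 12 by way of diol 13. Direct deoxygenation through the lactol was weighed against this; the lactol can open to an α-aryl aldehyde that epimerises, whereas 13 cannot. The forward steps are a hydride reduction that outruns enolisation and a Mitsunobu closure at a CH2 carbon.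

**12 from 10 and 11.** This is the strategic cut: C2–C3 and O1–C2 are broken together, releasing carbon monoxide 11 and the (E)-2-hydroxystilbene 10. One ring, two skeletal bonds and the stereocentre are removed at once, and 10 has no stereocentre. The forward reaction must put palladium on C3 and not on C4, choose one alkene face, and let the C8a phenol take the acyl group.

**10 from 2 and 7.** The C3=C4 double bond is cut by a Wittig disconnection into the ring A salicylaldehyde 2 and the ring B phosphonium salt 7 (used as ylide 8), with the E/Z mixture 9 in between. A Heck disconnection would need a ring A aryl halide that is not at hand, whereas both Wittig partners derive from phenolic aldehydes. The forward olefination must tolerate the free phenol of 2, and the geometry is corrected afterwards.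

**7 from 3, and 2 from 1.** Salt 7 goes back through benzylic alcohol 6 and aldehyde 5 to the monosilyl ether 4 and 2,4-dihydroxybenzaldehyde 3; aldehyde 2 is the monosilyl ether of 2,4-dihydroxy-6-methoxybenzaldehyde 1. Only O–Si, O–benzyl and C–P bonds are cut. In both aldehydes the hydroxyl next to the formyl group is hydrogen-bonded, so the para hydroxyl can be silylated alone.

## Roads not taken

**Alternative 1:** C3–C1' and C4–C4a are cut together and C3/C4 arrive as a two-carbon unit.
- Forward step: vinyllithium A2 adds to the ring B boronate 2-[2,2-dimethyl-5-(triisopropylsilyloxy)-2H-chromen-8-yl]-4,4,5,5-tetramethyl-1,3,2-dioxaborolane A1. Pd(OAc)2 with the ferrocenyl bisphosphine MandyPhos then couples the ate complex with the ring A triflate 2-methoxy-6-(methoxymethoxy)-4-(triisopropylsilyloxy)phenyl trifluoromethanesulfonate A3. Ring B shifts from boron to the neighbouring carbon while ring A is delivered to the terminal carbon, giving the (R)-secondary boronic ester A4.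
- Merits: conjunctive couplings of this kind have a strong record of enantiocontrol with aryl groups; three fragments meet in one step; ring D can be present from the start because no palladium hydride and no hydrogenolysis follow.
- Weak points: boron sits on C3 where C2 must go, so A4 still needs a one-carbon homologation, oxidation, acidic removal of the MOM group beside the chromene and a Mitsunobu closure before it reaches 20. No ring is closed in the key step. A3 is a doubly ortho-substituted, very electron-rich triflate and requires a 1,2,3,5-tetraoxygenated benzene, with one oxygen installed only to be lost. A1 needs ring D built and then borylated.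
- Comparison: on precedent for stereocontrol this road is better than the chosen one. The chosen plan sets against it that C2 arrives as 11 and closes ring C in the step that sets C3, and that both halves come from aldehydes with the natural oxygen pattern.

**Alternative 2:** C4–C4a and O1–C2 are cut and ring A acts as a carbon nucleophile.
- Forward step: a cinchona-derived primary amine with an acid cocatalyst turns the acrolein 2-[2,2-dimethyl-5-(triisopropylsilyloxy)-2H-chromen-8-yl]prop-2-enal A5 into its iminium ion. The ring carbon of 3-methoxy-5-(triisopropylsilyloxy)phenol A6 between hydroxyl and methoxy adds to the methylene end, the enamine is protonated at C3 under catalyst control, and the phenol closes on the aldehyde carbon to give the lactol A7.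
- Merits: metal-free, no pressure equipment, a simple ring A partner, ring D in place. Only an ionic deoxygenation of A7 and desilylation remain, which is four steps fewer after the key step than in the chosen plan; this advantage is real.
- Weak points: A6 has three nucleophilic ring carbons, and attack between hydroxyl and silyloxy would give the 7-methoxy-5-silyloxy isomer, held back only by the bulk of the silyl group. The stereocentre is made by proton delivery to an α-aryl enamine, and the same amine can re-form that enamine from the open hydroxy-aldehyde form of A7 and erase C3. A5 polymerises easily. The silane/Lewis acid reduction of A7 must be run beside the acid-sensitive ring D alkene.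
- Comparison: the chosen plan is longer, but the ring A position is fixed by the formyl carbon of 1, and C3 is formed under acidic conditions in a lactone that does not open.

**Alternative 3:** C3–C4 and O1–C2 are cut.
- Forward step: Cs2CO3 eliminates sulfinate from the sulfone 3-methoxy-2-[(4-methylbenzenesulfonyl)methyl]-5-(triisopropylsilyloxy)phenol A8 to give the ortho-quinone methide 5-methoxy-6-methylidene-3-(triisopropylsilyloxy)cyclohexa-2,4-dien-1-one A9. The acid [2,2-dimethyl-5-(triisopropylsilyloxy)-2H-chromen-8-yl]acetic acid A10, activated in the flask with pivaloyl chloride, enters the cycle of the isothiourea HyperBTM as a catalyst-bound enolate. It adds through C3 to the methylene carbon of A9, and the phenoxide lactonises to the dihydrocoumarin A11.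
- Merits: A11 is at the oxidation level of 12 and already carries ring D, so reduction, Mitsunobu closure and desilylation would finish in three steps after the key step against six here. The catalysis is operationally simple and its enolate chemistry is well understood. In convergence this road equals the chosen one, and in steps after the key step it is better.
- Weak points: stoichiometric carbonate is needed to form A9, yet the only stereocentre of A11 is α to an aryl ester and to ring B, so it is created and then left in a medium that can enolise it. A9 is deactivated by two donor oxygens and may dimerise; its methylene end is not prochiral, so all control rests on the enolate face against a small partner. Aryl silyl ethers are at risk with Cs2CO3. The steps saved at the end return in making A10 and A8.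
- Comparison: the chosen plan sets against it that C3 is formed without base, that both fragments are two to four steps from commercial aldehydes, and that ring D is delayed until nothing can harm it.

Key step: step 8

Assumption: 2,4-dihydroxy-6-methoxybenzaldehyde 1 is taken as purchasable, and since the sense of induction of DTBM-SEGPHOS in step 8 cannot be predicted, the R ligand is written and its antipode would be used if the sense proved opposite.

## Route

Step 1
Reactants: 1 2,4-dihydroxy-6-methoxybenzaldehyde
Product: 2 2-hydroxy-6-methoxy-4-(triisopropylsilyloxy)benzaldehyde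
Conditions: TIPSCl, imidazole, CH2Cl2, 0 °C to rt
Reagents that add atoms: triisopropylsilyl chloride, CC(C)[Si](Cl)(C(C)C)C(C)C
Why: Regioselective silylation of a 2,4-dihydroxybenzaldehyde; the 4-hydroxyl is the more acidic and unhindered phenol, while the 2-hydroxyl is held in a hydrogen bond to the formyl group and should stay free.

Step 2
Reactants: 3 2,4-dihydroxybenzaldehyde
Product: 4 2-hydroxy-4-(triisopropylsilyloxy)benzaldehyde
Conditions: TIPSCl, imidazole, CH2Cl2, 0 °C to rt
Reagents that add atoms: triisopropylsilyl chloride, CC(C)[Si](Cl)(C(C)C)C(C)C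
Why: The same regioselective silylation of the non-chelated para hydroxyl as in step 1.

Step 3
Reactants: 4 2-hydroxy-4-(triisopropylsilyloxy)benzaldehyde
Product: 5 2-(benzyloxy)-4-(triisopropylsilyloxy)benzaldehyde
Conditions: BnOH, PPh3, DIAD, THF, 0 °C to rt
Reagents that add atoms: benzyl alcohol, OCc1ccccc1
Why: Mitsunobu etherification of the remaining acidic salicylaldehyde phenol; the neutral conditions avoid carbonate bases, which can cleave or shift an aryl silyl ether para to a formyl group.

Step 4
Reactants: 5 2-(benzyloxy)-4-(triisopropylsilyloxy)benzaldehyde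
Product: 6 [2-(benzyloxy)-4-(triisopropylsilyloxy)phenyl]methanol
Conditions: NaBH4, THF–EtOH, 0 °C
Reagents that add atoms: none
Why: Borohydride reduction of an aryl aldehyde; benzyl and aryl silyl ethers are inert at 0 °C.

Step 5
Reactants: 6 [2-(benzyloxy)-4-(triisopropylsilyloxy)phenyl]methanol
Product: 7 {[2-(benzyloxy)-4-(triisopropylsilyloxy)phenyl]methyl}triphenylphosphonium bromide
Conditions: PPh3·HBr, MeCN, 60 °C
Reagents that add atoms: triphenylphosphine hydrobromide, Br.c1ccc(P(c2ccccc2)c2ccccc2)cc1
Why: Direct phosphonium salt formation from an electron-rich benzylic alcohol; HBr ionises the alcohol to an oxygen-stabilised benzylic cation that PPh3 captures, which avoids isolating a labile benzylic bromide.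

Step 6
Reactants: 7 {[2-(benzyloxy)-4-(triisopropylsilyloxy)phenyl]methyl}triphenylphosphonium bromide; 2 2-hydroxy-6-methoxy-4-(triisopropylsilyloxy)benzaldehyde
Product: 9 2-{2-[2-(benzyloxy)-4-(triisopropylsilyloxy)phenyl]ethenyl}-3-methoxy-5-(triisopropylsilyloxy)phenol as an E/Z mixture, via phosphonium ylide 8 (not isolated)
Conditions: LiN(SiMe3)2 (about 2.3 equiv), THF, −78 °C to rt
Reagents that add atoms: none
Why: Wittig olefination with a semistabilised benzylidene ylide; the extra equivalent of base holds 2 as its lithium phenoxide, which the reactive ylide should still attack. The E/Z ratio does not matter because step 7 equilibrates the alkene.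

Step 7
Reactants: 9 2-{2-[2-(benzyloxy)-4-(triisopropylsilyloxy)phenyl]ethenyl}-3-methoxy-5-(triisopropylsilyloxy)phenol as an E/Z mixture
Product: 10 (E)-2-{2-[2-(benzyloxy)-4-(triisopropylsilyloxy)phenyl]ethenyl}-3-methoxy-5-(triisopropylsilyloxy)phenol
Conditions: I2 (5 mol %), toluene, 80 °C; aq. Na2S2O3
Reagents that add atoms: none
Why: Iodine-catalysed Z to E isomerisation of a stilbene by reversible addition of an iodine atom; the E isomer is the thermodynamic product.

Step 8
Reactants: 10 (E)-2-{2-[2-(benzyloxy)-4-(triisopropylsilyloxy)phenyl]ethenyl}-3-methoxy-5-(triisopropylsilyloxy)phenol; 11 carbon monoxide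
Product: 12 (3R)-3-[2-(benzyloxy)-4-(triisopropylsilyloxy)phenyl]-5-methoxy-7-(triisopropylsilyloxy)chroman-2-one
Conditions: Pd(OAc)2 (5 mol %), (R)-DTBM-SEGPHOS (6 mol %), p-TsOH·H2O (10 mol %), CO (30 bar), toluene, 60 °C
Reagents that add atoms: none
Why: Proposed new method: zerovalent palladium formed in the flask is protonated by TsOH to a cationic bisphosphine palladium hydride, which adds across C3=C4 of 10 with hydrogen on C4 and palladium on C3; CO then inserts into the Pd–C3 bond with retention, and the phenol on C8a attacks the acyl carbon, releasing 12 and the hydride. The closest known reactions are the palladium-catalysed cyclocarbonylation of 2-vinylphenols and 2-allylphenols to lactones and the enantioselective palladium-catalysed hydroesterification of vinylarenes with chiral bisphosphines; an internal stilbene with an ortho phenol as the nucleophile has not been taken through this sequence enantioselectively. Ring C closes by 6-exo-trig acyl substitution, O1 attacking the acyl carbon C2 with the Pd–C bond outside the ring. The C3 stereocentre is controlled by the chiral bisphosphine, which selects the alkene face in the hydropalladation, and CO insertion with retention carries that choice into the product. The step needs palladium on C3 and not on C4, which would end in a five-membered lactone: ring B offers a free ortho carbon (C6') for an η3-benzyl palladium, whereas ring A has both ortho positions substituted and is twisted out of the alkene plane, so the benzyl complex beside ring A is disfavoured, and because hydropalladation is reversible the six-membered lactonisation can drain the C3 acyl. The medium is acidic and free of base, so the α-aryl lactone stereocentre should not be enolised, and the TIPS and benzyl ethers are untouched.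

Step 9
Reactants: 12 (3R)-3-[2-(benzyloxy)-4-(triisopropylsilyloxy)phenyl]-5-methoxy-7-(triisopropylsilyloxy)chroman-2-one
Product: 13 (2R)-2-[2-(benzyloxy)-4-(triisopropylsilyloxy)phenyl]-3-[2-hydroxy-6-methoxy-4-(triisopropylsilyloxy)phenyl]propan-1-ol
Conditions: LiBH4, THF, 0 °C
Reagents that add atoms: none
Why: Hydride reduction of an aryl ester (the lactone) to the primary alcohol and the phenol; the fast reduction at 0 °C should outrun enolisation at C3, and LiBH4 spares aryl silyl ethers.

Step 10
Reactants: 13 (2R)-2-[2-(benzyloxy)-4-(triisopropylsilyloxy)phenyl]-3-[2-hydroxy-6-methoxy-4-(triisopropylsilyloxy)phenyl]propan-1-ol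
Product: 14 (3R)-3-[2-(benzyloxy)-4-(triisopropylsilyloxy)phenyl]-5-methoxy-7-(triisopropylsilyloxy)chromane
Conditions: PPh3, DIAD, THF, 0 °C to rt
Reagents that add atoms: none
Why: Intramolecular Mitsunobu etherification, the standard ring closure of isoflavans; the only acidic hydroxyl (the phenol) displaces the activated primary alcohol in a 6-exo-tet closure at a CH2 carbon, so C3 is not touched.

Step 11
Reactants: 14 (3R)-3-[2-(benzyloxy)-4-(triisopropylsilyloxy)phenyl]-5-methoxy-7-(triisopropylsilyloxy)chromane
Product: 15 2-[(3R)-5-methoxy-7-(triisopropylsilyloxy)chroman-3-yl]-5-(triisopropylsilyloxy)phenol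
Conditions: H2 (1 atm), Pd/C (palladium metal on carbon), EtOAc, rt
Reagents that add atoms: none
Why: Hydrogenolysis of a benzyl aryl ether; aryl silyl ethers and the aryl–O bond of the chromane are stable, and no alkene is present yet.

Step 12
Reactants: 15 2-[(3R)-5-methoxy-7-(triisopropylsilyloxy)chroman-3-yl]-5-(triisopropylsilyloxy)phenol; 16 3-chloro-3-methylbut-1-yne
Product: 17 (3R)-5-methoxy-3-[2-(2-methylbut-3-yn-2-yloxy)-4-(triisopropylsilyloxy)phenyl]-7-(triisopropylsilyloxy)chromane
Conditions: DBU, CuCl2·2H2O (cat.), MeCN, 0 °C to rt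
Reagents that add atoms: none
Why: Copper-catalysed O-alkylation of a phenol with a tertiary propargylic chloride, the standard entry to aryl 1,1-dimethylpropargyl ethers; only one phenol is free.

Step 13
Reactants: 17 (3R)-5-methoxy-3-[2-(2-methylbut-3-yn-2-yloxy)-4-(triisopropylsilyloxy)phenyl]-7-(triisopropylsilyloxy)chromane
Product: 20 (3R)-3-[2,2-dimethyl-5-(triisopropylsilyloxy)-2H-chromen-8-yl]-5-methoxy-7-(triisopropylsilyloxy)chromane, via ortho-allenylphenol 18 (not isolated), via ortho-quinone methide 19 (not isolated)
Conditions: o-xylene, 140 °C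
Reagents that add atoms: none
Why: Thermal aryl propargyl Claisen rearrangement to C3', the only free ortho position, followed by enolisation, 1,5-hydrogen shift and oxa-6π electrocyclisation, the classical route to 2,2-dimethyl-2H-chromenes. A shift to the substituted C1' cannot rearomatise and reverts, and C3 is not involved.

Step 14
Reactants: 20 (3R)-3-[2,2-dimethyl-5-(triisopropylsilyloxy)-2H-chromen-8-yl]-5-methoxy-7-(triisopropylsilyloxy)chromane
Product: 21 (3R)-3-(5-hydroxy-2,2-dimethyl-2H-chromen-8-yl)-5-methoxychroman-7-ol
Conditions: Bu4NF, THF, 0 °C, under argon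
Reagents that add atoms: none
Why: Fluoride cleavage of both aryl silyl ethers; the chromene alkene, the ethers and C3 are inert to Bu4NF.

## Compound list

1 | 2,4-dihydroxy-6-methoxybenzaldehyde | COc1cc(O)cc(O)c1C=O | starting material
2 | 2-hydroxy-6-methoxy-4-(triisopropylsilyloxy)benzaldehyde | COc1cc(O[Si](C(C)C)(C(C)C)C(C)C)cc(O)c1C=O | intermediate
3 | 2,4-dihydroxybenzaldehyde | O=Cc1ccc(O)cc1O | starting material
4 | 2-hydroxy-4-(triisopropylsilyloxy)benzaldehyde | O=Cc1ccc(O[Si](C(C)C)(C(C)C)C(C)C)cc1O | intermediate
5 | 2-(benzyloxy)-4-(triisopropylsilyloxy)benzaldehyde | O=Cc1ccc(O[Si](C(C)C)(C(C)C)C(C)C)cc1OCc1ccccc1 | intermediate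
6 | [2-(benzyloxy)-4-(triisopropylsilyloxy)phenyl]methanol | OCc1ccc(O[Si](C(C)C)(C(C)C)C(C)C)cc1OCc1ccccc1 | intermediate
7 | {[2-(benzyloxy)-4-(triisopropylsilyloxy)phenyl]methyl}triphenylphosphonium bromide | CC(C)[Si](Oc1ccc(C[P+](c2ccccc2)(c2ccccc2)c2ccccc2)c(OCc2ccccc2)c1)(C(C)C)C(C)C.[Br-] | intermediate
8 | {[2-(benzyloxy)-4-(triisopropylsilyloxy)phenyl]methylidene}triphenylphosphorane (ylide, not isolated) | CC(C)[Si](Oc1ccc(C=P(c2ccccc2)(c2ccccc2)c2ccccc2)c(OCc2ccccc2)c1)(C(C)C)C(C)C | intermediate
9 | 2-{2-[2-(benzyloxy)-4-(triisopropylsilyloxy)phenyl]ethenyl}-3-methoxy-5-(triisopropylsilyloxy)phenol, E/Z mixture | COc1cc(O[Si](C(C)C)(C(C)C)C(C)C)cc(O)c1C=Cc1ccc(O[Si](C(C)C)(C(C)C)C(C)C)cc1OCc1ccccc1 | intermediate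
10 | (E)-2-{2-[2-(benzyloxy)-4-(triisopropylsilyloxy)phenyl]ethenyl}-3-methoxy-5-(triisopropylsilyloxy)phenol | COc1cc(O[Si](C(C)C)(C(C)C)C(C)C)cc(O)c1/C=C/c1ccc(O[Si](C(C)C)(C(C)C)C(C)C)cc1OCc1ccccc1 | intermediate
11 | carbon monoxide | [C-]#[O+] | starting material
12 | (3R)-3-[2-(benzyloxy)-4-(triisopropylsilyloxy)phenyl]-5-methoxy-7-(triisopropylsilyloxy)chroman-2-one | COc1cc(O[Si](C(C)C)(C(C)C)C(C)C)cc2c1C[C@H](c1ccc(O[Si](C(C)C)(C(C)C)C(C)C)cc1OCc1ccccc1)C(=O)O2 | intermediate
13 | (2R)-2-[2-(benzyloxy)-4-(triisopropylsilyloxy)phenyl]-3-[2-hydroxy-6-methoxy-4-(triisopropylsilyloxy)phenyl]propan-1-ol | COc1cc(O[Si](C(C)C)(C(C)C)C(C)C)cc(O)c1C[C@H](c1ccc(O[Si](C(C)C)(C(C)C)C(C)C)cc1OCc1ccccc1)CO | intermediate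
14 | (3R)-3-[2-(benzyloxy)-4-(triisopropylsilyloxy)phenyl]-5-methoxy-7-(triisopropylsilyloxy)chromane | COc1cc(O[Si](C(C)C)(C(C)C)C(C)C)cc2c1C[C@H](c1ccc(O[Si](C(C)C)(C(C)C)C(C)C)cc1OCc1ccccc1)CO2 | intermediate
15 | 2-[(3R)-5-methoxy-7-(triisopropylsilyloxy)chroman-3-yl]-5-(triisopropylsilyloxy)phenol | COc1cc(O[Si](C(C)C)(C(C)C)C(C)C)cc2c1C[C@H](c1ccc(O[Si](C(C)C)(C(C)C)C(C)C)cc1O)CO2 | intermediate
16 | 3-chloro-3-methylbut-1-yne | CC(C)(Cl)C#C | starting material
17 | (3R)-5-methoxy-3-[2-(2-methylbut-3-yn-2-yloxy)-4-(triisopropylsilyloxy)phenyl]-7-(triisopropylsilyloxy)chromane | COc1cc(O[Si](C(C)C)(C(C)C)C(C)C)cc2c1C[C@H](c1ccc(O[Si](C(C)C)(C(C)C)C(C)C)cc1OC(C)(C)C#C)CO2 | intermediate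
18 | 6-[(3R)-5-methoxy-7-(triisopropylsilyloxy)chroman-3-yl]-2-(3-methylbuta-1,2-dien-1-yl)-3-(triisopropylsilyloxy)phenol (ortho-allenylphenol, not isolated) | COc1cc(O[Si](C(C)C)(C(C)C)C(C)C)cc2c1C[C@H](c1ccc(O[Si](C(C)C)(C(C)C)C(C)C)c(C=C=C(C)C)c1O)CO2 | intermediate
19 | 2-[(3R)-5-methoxy-7-(triisopropylsilyloxy)chroman-3-yl]-6-(3-methylbut-2-en-1-ylidene)-5-(triisopropylsilyloxy)cyclohexa-2,4-dien-1-one (ortho-quinone methide, not isolated) | COc1cc(O[Si](C(C)C)(C(C)C)C(C)C)cc2c1C[C@H](C1=CC=C(O[Si](C(C)C)(C(C)C)C(C)C)C(=CC=C(C)C)C1=O)CO2 | intermediate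
20 | (3R)-3-[2,2-dimethyl-5-(triisopropylsilyloxy)-2H-chromen-8-yl]-5-methoxy-7-(triisopropylsilyloxy)chromane | COc1cc(O[Si](C(C)C)(C(C)C)C(C)C)cc2c1C[C@H](c1ccc(O[Si](C(C)C)(C(C)C)C(C)C)c3c1OC(C)(C)C=C3)CO2 | intermediate
21 | (3R)-3-(5-hydroxy-2,2-dimethyl-2H-chromen-8-yl)-5-methoxychroman-7-ol | COc1cc(O)cc2c1C[C@H](c1ccc(O)c3c1OC(C)(C)C=C3)CO2 | target

## Step count and least certain steps

Total: 14 steps. Longest linear sequence: 13 steps (from 3 through steps 2 to 14); the ring A branch from 1 joins after one step.

**Step 8 (key step, proposed new method).**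
- Most likely failures: hydropalladation with the opposite regiochemistry, leading to closure of a five-membered lactone; poor facial selectivity, since the two faces of a stilbene differ little towards a crowded cationic hydride; slow insertion of the hindered, electron-rich internal alkene; acid-catalysed addition of the phenol across the alkene; partial enolisation of the product on long heating.
- Fallback (known chemistry): it leaves the route at aldehydes 5 and 2 and rejoins it at 14, replacing steps 4 to 10.
  - Wittig reaction of 5 with Ph3P=CHOMe (from MeOCH2PPh3Cl and KN(SiMe3)2) gives the enol ether 2-(benzyloxy)-1-(2-methoxyethenyl)-4-(triisopropylsilyloxy)benzene F1.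
  - Brief aqueous acid hydrolysis gives [2-(benzyloxy)-4-(triisopropylsilyloxy)phenyl]acetaldehyde F2, and Pinnick oxidation (NaClO2, NaH2PO4, 2-methylbut-2-ene) gives [2-(benzyloxy)-4-(triisopropylsilyloxy)phenyl]acetic acid F3.
  - Acylation of the phenol of 2 with F3 (EDC·HCl, DMAP) and intramolecular Knoevenagel condensation (Et3N), a mild form of the Perkin coumarin synthesis, give 3-[2-(benzyloxy)-4-(triisopropylsilyloxy)phenyl]-5-methoxy-7-(triisopropylsilyloxy)-2H-chromen-2-one F4.
  - i-Bu2AlH reduces F4 to (Z)-2-[2-(benzyloxy)-4-(triisopropylsilyloxy)phenyl]-3-[2-hydroxy-6-methoxy-4-(triisopropylsilyloxy)phenyl]prop-2-en-1-ol F5, and Mitsunobu closure (PPh3, DIAD) gives 3-[2-(benzyloxy)-4-(triisopropylsilyloxy)phenyl]-5-methoxy-7-(triisopropylsilyloxy)-2H-chromene F6.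
  - Iridium-catalysed asymmetric hydrogenation of this 3-aryl-2H-chromene ([Ir(cod)Cl]2, a chiral phosphine–oxazoline ligand, Na[B(3,5-(CF3)2C6H3)4], H2, CH2Cl2), a known enantioselective entry to isoflavans that leaves benzyl ethers intact, gives 14.

**Step 6 (Wittig reaction).**
- Most likely failure: the lithium phenoxide of 2 is a strongly deactivated carbonyl (three donor oxygens, one anionic), so addition of the ylide may stall and the ylide may decompose first.
- Fallback: the polarity of the olefination is reversed. It leaves the route at 2 and 5 and rejoins it at 9, and ring B then needs only steps 2 and 3.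
  - NaBH4 reduces 2 to 2-(hydroxymethyl)-3-methoxy-5-(triisopropylsilyloxy)phenol F7.
  - Without purification, PPh3·HBr converts F7 into [2-hydroxy-6-methoxy-4-(triisopropylsilyloxy)benzyl]triphenylphosphonium bromide F8.
  - The ylide of F8 (two equivalents of base) is combined with the non-phenolic, more electrophilic aldehyde 5 to give 9.

**Step 13 (Claisen rearrangement and electrocyclisation; step 12 shares the risk).**
- Most likely failures: the shift must deliver carbon to C3', which lies between O2' and the bulky silyloxy group on C4'; slow rearrangement at the temperature needed invites ionisation and loss of the tertiary propargyl group. In step 12, elimination of 16 at the hindered phenol may compete.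
- Fallback: it leaves the route at 15 and rejoins it at 20, replacing steps 12 and 13. Phenol 15 is heated with 3-methylbut-2-enal, PhB(OH)2 and AcOH in toluene. Ortho-specific condensation at C3' through the aryl boronate, loss of water to the same ortho-quinone methide 19 and oxa-6π electrocyclisation should give 20 directly; no new isolable compound arises.

**Step 9 (lactone reduction).**
- Most likely failures: partial epimerisation at C3 through enolisation of the aryl ester by basic alkoxyborohydride species before hydride delivery, or attack on an aryl silyl ether.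
- Fallback: it leaves the route at 12 and rejoins it at 14, replacing steps 9 and 10 with non-basic, Lewis-acidic reagents at low temperature. i-Bu2AlH (CH2Cl2, −78 °C) gives the lactol (3R)-3-[2-(benzyloxy)-4-(triisopropylsilyloxy)phenyl]-5-methoxy-7-(triisopropylsilyloxy)chroman-2-ol F9, and Et3SiH with BF3·OEt2 (CH2Cl2, −78 °C) reduces F9 to 14.

## Further compounds

F1 | step 8 | 2-(benzyloxy)-1-(2-methoxyethenyl)-4-(triisopropylsilyloxy)benzene (E/Z mixture) | COC=Cc1ccc(O[Si](C(C)C)(C(C)C)C(C)C)cc1OCc1ccccc1
F2 | step 8 | [2-(benzyloxy)-4-(triisopropylsilyloxy)phenyl]acetaldehyde | O=CCc1ccc(O[Si](C(C)C)(C(C)C)C(C)C)cc1OCc1ccccc1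
F3 | step 8 | [2-(benzyloxy)-4-(triisopropylsilyloxy)phenyl]acetic acid | OC(=O)Cc1ccc(O[Si](C(C)C)(C(C)C)C(C)C)cc1OCc1ccccc1
F4 | step 8 | 3-[2-(benzyloxy)-4-(triisopropylsilyloxy)phenyl]-5-methoxy-7-(triisopropylsilyloxy)-2H-chromen-2-one | COc1cc(O[Si](C(C)C)(C(C)C)C(C)C)cc2oc(=O)c(-c3ccc(O[Si](C(C)C)(C(C)C)C(C)C)cc3OCc3ccccc3)cc12
F5 | step 8 | (Z)-2-[2-(benzyloxy)-4-(triisopropylsilyloxy)phenyl]-3-[2-hydroxy-6-methoxy-4-(triisopropylsilyloxy)phenyl]prop-2-en-1-ol | COc1cc(O[Si](C(C)C)(C(C)C)C(C)C)cc(O)c1/C=C(\CO)c1ccc(O[Si](C(C)C)(C(C)C)C(C)C)cc1OCc1ccccc1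
F6 | step 8 | 3-[2-(benzyloxy)-4-(triisopropylsilyloxy)phenyl]-5-methoxy-7-(triisopropylsilyloxy)-2H-chromene | COc1cc(O[Si](C(C)C)(C(C)C)C(C)C)cc2c1C=C(c1ccc(O[Si](C(C)C)(C(C)C)C(C)C)cc1OCc1ccccc1)CO2
F7 | step 6 | 2-(hydroxymethyl)-3-methoxy-5-(triisopropylsilyloxy)phenol | COc1cc(O[Si](C(C)C)(C(C)C)C(C)C)cc(O)c1CO
F8 | step 6 | [2-hydroxy-6-methoxy-4-(triisopropylsilyloxy)benzyl]triphenylphosphonium bromide | COc1cc(O[Si](C(C)C)(C(C)C)C(C)C)cc(O)c1C[P+](c1ccccc1)(c1ccccc1)c1ccccc1.[Br-]
F0 | step 13 | none | none
F9 | step 9 | (3R)-3-[2-(benzyloxy)-4-(triisopropylsilyloxy)phenyl]-5-methoxy-7-(triisopropylsilyloxy)chroman-2-ol (both anomers) | COc1cc(O[Si](C(C)C)(C(C)C)C(C)C)cc2c1C[C@H](c1ccc(O[Si](C(C)C)(C(C)C)C(C)C)cc1OCc1ccccc1)C(O)O2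
A1 | alternative 1 | 2-[2,2-dimethyl-5-(triisopropylsilyloxy)-2H-chromen-8-yl]-4,4,5,5-tetramethyl-1,3,2-dioxaborolane | CC1(C)OB(c2ccc(O[Si](C(C)C)(C(C)C)C(C)C)c3c2OC(C)(C)C=C3)OC1(C)C
A2 | alternative 1 | vinyllithium | [Li]C=C
A3 | alternative 1 | 2-methoxy-6-(methoxymethoxy)-4-(triisopropylsilyloxy)phenyl trifluoromethanesulfonate | COCOc1cc(O[Si](C(C)C)(C(C)C)C(C)C)cc(OC)c1OS(=O)(=O)C(F)(F)F
A4 | alternative 1 | 2-{(1R)-1-[2,2-dimethyl-5-(triisopropylsilyloxy)-2H-chromen-8-yl]-2-[2-methoxy-6-(methoxymethoxy)-4-(triisopropylsilyloxy)phenyl]ethyl}-4,4,5,5-tetramethyl-1,3,2-dioxaborolane | COc1cc(O[Si](C(C)C)(C(C)C)C(C)C)cc(OCOC)c1C[C@H](c1ccc(O[Si](C(C)C)(C(C)C)C(C)C)c2c1OC(C)(C)C=C2)B1OC(C)(C)C(C)(C)O1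
A5 | alternative 2 | 2-[2,2-dimethyl-5-(triisopropylsilyloxy)-2H-chromen-8-yl]prop-2-enal | C=C(C=O)c1ccc(O[Si](C(C)C)(C(C)C)C(C)C)c2c1OC(C)(C)C=C2
A6 | alternative 2 | 3-methoxy-5-(triisopropylsilyloxy)phenol | COc1cc(O)cc(O[Si](C(C)C)(C(C)C)C(C)C)c1
A7 | alternative 2 | (3R)-3-[2,2-dimethyl-5-(triisopropylsilyloxy)-2H-chromen-8-yl]-5-methoxy-7-(triisopropylsilyloxy)chroman-2-ol (both anomers) | COc1cc(O[Si](C(C)C)(C(C)C)C(C)C)cc2c1C[C@H](c1ccc(O[Si](C(C)C)(C(C)C)C(C)C)c3c1OC(C)(C)C=C3)C(O)O2
A8 | alternative 3 | 3-methoxy-2-[(4-methylbenzenesulfonyl)methyl]-5-(triisopropylsilyloxy)phenol | COc1cc(O[Si](C(C)C)(C(C)C)C(C)C)cc(O)c1CS(=O)(=O)c1ccc(C)cc1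
A9 | alternative 3 | 5-methoxy-6-methylidene-3-(triisopropylsilyloxy)cyclohexa-2,4-dien-1-one | C=C1C(=O)C=C(O[Si](C(C)C)(C(C)C)C(C)C)C=C1OC
A10 | alternative 3 | [2,2-dimethyl-5-(triisopropylsilyloxy)-2H-chromen-8-yl]acetic acid | OC(=O)Cc1ccc(O[Si](C(C)C)(C(C)C)C(C)C)c2c1OC(C)(C)C=C2
A11 | alternative 3 | (3R)-3-[2,2-dimethyl-5-(triisopropylsilyloxy)-2H-chromen-8-yl]-5-methoxy-7-(triisopropylsilyloxy)chroman-2-one | COc1cc(O[Si](C(C)C)(C(C)C)C(C)C)cc2c1C[C@H](c1ccc(O[Si](C(C)C)(C(C)C)C(C)C)c3c1OC(C)(C)C=C3)C(=O)O2
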